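**Retrosynthetic overview**
1. Target ⇐ its bis(triisopropylsilyl) ether by acid-free fluoride desilylation (last step).
2. Furofuran: both benzylic C–O bonds are closed together by double reductive cycloetherification of a 1,4-diaryl-2,3-bis(hydroxymethyl)butane-1,4-dione. Hydride enters each oxocarbenium ion from the convex face, which puts both aryl groups endo (all four ring hydrogens cis).
3. Diketo-diol ⇐ C2-symmetric bis-lactone (3aS,6aS)-tetrahydrofuro[3,4-c]furan-1,4-dione + ring A aryllithium + dihydrobenzofuranyl (rings B and C) aryllithium.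
4. Bis-lactone ⇐ achiral 2,3-bis(hydroxymethyl)butane-1,4-diol by a new enantiotopos-selective double oxidative lactonisation (C–O ring closures that set C-3a/C-6a) ⇐ tetraethyl ethane-1,1,2,2-tetracarboxylate.
5. cis-Dihydrobenzofuran bromide ⇐ Mitsunobu aryl benzyl ether (C–O) of 4-bromo-2-iodo-6-methoxyphenol, then diazoacetate coupling and Rh-carbene C–H insertion. Ring order: dihydrobenzofuran, then the two lactone rings, then the two tetrahydrofuran rings.

Assumption: the SMILES is read literally, i.e. a (1S,3aS,4S,6aS) furofuran with both aryl groups endo and a cis-(2S,3S) dihydrobenzofuran; the sense of induction written for the chiral catalysts of steps 6 and 10 must be confirmed in a pilot run and the antipodal catalyst used if it is opposite.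

**Route**

Step 1
Reactants: 1 vanillin (4-hydroxy-3-methoxybenzaldehyde)
Product: 2 3-methoxy-4-(triisopropylsilyloxy)benzaldehyde
Conditions: TIPSCl, imidazole, DMF, rt
Reagents that add atoms: chlorotriisopropylsilane (TIPSCl), CC(C)[Si](Cl)(C(C)C)C(C)C
Why: Phenol silylation (silyl ether formation); the TIPS ether tolerates the Mitsunobu, Pd, Rh, hydride, organolithium and BF3 steps and is cleaved at the end by fluoride without acid.

Step 2
Reactants: 2 3-methoxy-4-(triisopropylsilyloxy)benzaldehyde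
Product: 3 [3-methoxy-4-(triisopropylsilyloxy)phenyl]methanol
Conditions: NaBH4, MeOH, 0 °C
Reagents that add atoms: none
Why: Borohydride reduction of the aldehyde gives the primary benzylic alcohol needed for the Mitsunobu coupling, and the aryl silyl ether is untouched at 0 °C.

Step 3
Reactants: 4 4-bromo-2-methoxyphenol
Product: 5 4-bromo-2-iodo-6-methoxyphenol
Conditions: NIS, TsOH·H2O (10 mol%), MeCN, 0 °C to rt
Reagents that add atoms: N-iodosuccinimide (NIS), O=C1CCC(=O)N1I
Why: Electrophilic aromatic iodination; with the para position blocked by bromine the phenol directs iodine to its only free ortho position, giving a C–I handle that is later differentiated from C–Br.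

Step 4
Reactants: 5 4-bromo-2-iodo-6-methoxyphenol; 3 [3-methoxy-4-(triisopropylsilyloxy)phenyl]methanol
Product: 6 5-bromo-1-iodo-3-methoxy-2-{[3-methoxy-4-(triisopropylsilyloxy)benzyl]oxy}benzene
Conditions: PPh3, DIAD, THF, 0 °C to rt
Reagents that add atoms: none
Why: Mitsunobu etherification (C–O bond formation) alkylates the acidic, doubly ortho-substituted phenol with the primary benzylic alcohol under neutral conditions and creates the O–CH2Ar bond that becomes O-1–C-2 of the dihydrobenzofuran.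

Step 5
Reactants: 6 5-bromo-1-iodo-3-methoxy-2-{[3-methoxy-4-(triisopropylsilyloxy)benzyl]oxy}benzene; 7 ethyl diazoacetate
Product: 8 ethyl 2-(5-bromo-3-methoxy-2-{[3-methoxy-4-(triisopropylsilyloxy)benzyl]oxy}phenyl)-2-diazoacetate
Conditions: Pd(PPh3)4 (5 mol%), Et3N, Bu4NBr, MeCN, rt to 45 °C
Reagents that add atoms: none
Why: Pd-catalysed cross-coupling of an aryl iodide with ethyl diazoacetate (C–H arylation with retention of the diazo group); zerovalent palladium inserts into C–I far faster than into C–Br at this temperature, so the aryldiazoacetate forms in one step and the bromide is kept.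

Step 6
Reactants: 8 ethyl 2-(5-bromo-3-methoxy-2-{[3-methoxy-4-(triisopropylsilyloxy)benzyl]oxy}phenyl)-2-diazoacetate
Product: 9 ethyl (2S,3R)-5-bromo-7-methoxy-2-[3-methoxy-4-(triisopropylsilyloxy)phenyl]-2,3-dihydro-1-benzofuran-3-carboxylate (2,3-cis)
Conditions: Rh2(R-PTTL)4 (dirhodium tetrakis[N-phthaloyl-(R)-tert-leucinate], 1 mol%), toluene, −60 °C
Reagents that add atoms: none
Why: Enantioselective intramolecular Rh-carbene 1,5 C–H insertion into the electron-rich ArCH2–O group closes the five-membered ring; the concerted, catalyst-bound insertion sets C-2 and C-3 together and gives the kinetic cis ester in high ee, as is established for 2-(benzyloxy)aryl diazoacetates with this catalyst.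

Step 7
Reactants: 9 ethyl (2S,3R)-5-bromo-7-methoxy-2-[3-methoxy-4-(triisopropylsilyloxy)phenyl]-2,3-dihydro-1-benzofuran-3-carboxylate
Product: 10 {(2S,3S)-5-bromo-7-methoxy-2-[3-methoxy-4-(triisopropylsilyloxy)phenyl]-2,3-dihydro-1-benzofuran-3-yl}methanol
Conditions: DIBAL-H (i-Bu2AlH), CH2Cl2, −78 to −20 °C; aqueous potassium sodium tartrate
Reagents that add atoms: none
Why: Ester reduction with DIBAL-H under non-basic, low-temperature conditions gives the primary alcohol before the base-labile cis C-3 centre can epimerise (afterwards it is no longer epimerisable), and the aryl bromide and silyl ether survive.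

Step 8
Reactants: 4 4-bromo-2-methoxyphenol
Product: 11 (4-bromo-2-methoxyphenoxy)triisopropylsilane
Conditions: TIPSCl, imidazole, DMF, rt
Reagents that add atoms: chlorotriisopropylsilane (TIPSCl), CC(C)[Si](Cl)(C(C)C)C(C)C
Why: Phenol silylation gives the ring A bromide in a form compatible with bromine–lithium exchange and with the later Lewis acid step.

Step 9
Reactants: 12 tetraethyl ethane-1,1,2,2-tetracarboxylate
Product: 13 2,3-bis(hydroxymethyl)butane-1,4-diol
Conditions: LiAlH4 (excess), THF, reflux (inverse addition); H2O, 15% NaOH; hot EtOH extraction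
Reagents that add atoms: none
Why: Exhaustive LiAlH4 reduction of the four malonate-type esters (inverse addition to excess hydride to outrun enolisation) gives the achiral C6 tetraol.

Step 10
Reactants: 13 2,3-bis(hydroxymethyl)butane-1,4-diol
Product: 15 (3aS,6aS)-tetrahydrofuro[3,4-c]furan-1,4-dione [(1S,5S)-3,7-dioxabicyclo[3.3.0]octane-2,6-dione], via cis mono-lactone diol 14 (not isolated)
Conditions: Cp*Ir[(S,S)-TsNCHPhCHPhNH] (3 mol%), acetone/t-BuOH 4:1, 30 °C
Reagents that add atoms: none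
Why: Proposed new method: enantiotopos-selective double transfer-dehydrogenative lactonisation of an achiral tetraol, in which the chiral 16-electron amido complex of trivalent iridium removes H2 (metal–ligand bifunctional, acetone as acceptor) preferentially from the pro-S hydroxymethyl group of each CH(CH2OH)2 unit, the γ-hydroxy aldehyde closes to a lactol (C–O bond formation) that is dehydrogenated irreversibly to the lactone, only the cis mono-lactone 14 can close the second ring, and a wrong choice at either centre ends in a trans mono-lactone or the meso 2,8-dione, so the (3aS,6aS) product is enriched by double selection (Horeau-type amplification) and both ring-fusion stereocentres are set; the closest known reactions are the asymmetric oxidative lactonisation of meso-1,4-diols with Cp*Ir or Cp*Ru amido catalysts in acetone and the alcohol-dehydrogenase oxidation of meso-diols to lactones.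

Step 11
Reactants: 10 {(2S,3S)-5-bromo-7-methoxy-2-[3-methoxy-4-(triisopropylsilyloxy)phenyl]-2,3-dihydro-1-benzofuran-3-yl}methanol; 15 (3aS,6aS)-tetrahydrofuro[3,4-c]furan-1,4-dione; 11 (4-bromo-2-methoxyphenoxy)triisopropylsilane
Product: 19 (2S,3S)-1-[(2S,3S)-3-(hydroxymethyl)-7-methoxy-2-[3-methoxy-4-(triisopropylsilyloxy)phenyl]-2,3-dihydro-1-benzofuran-5-yl]-2,3-bis(hydroxymethyl)-4-[3-methoxy-4-(triisopropylsilyloxy)phenyl]butane-1,4-dione, via aryllithium alkoxide 16 (not isolated), via lithium hemiketalate lactone 17 (not isolated), via ring A aryllithium 18 (not isolated)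
Conditions: 10, n-BuLi (2.1 equiv), THF, −78 °C; cannulate into 15 (1.3 equiv), THF, −78 °C; then 18 [from 11 (2.6 equiv), n-BuLi, THF, −78 °C]; aq NH4Cl, −78 °C; crude used directly
Reagents that add atoms: none
Why: Bromine–lithium exchange followed by 1,2-addition of aryllithiums to lactones, which stops at the tetrahedral lithium hemiketalate at −78 °C; because 15 is C2-symmetric its two carbonyls are homotopic, so the limiting aryllithium 16 gives one mono-adduct whose negative charge retards a second attack, the cheap aryllithium 18 then takes the remaining lactone, and no stereocentre is touched.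

Step 12
Reactants: 19 the diketo-diol of step 11
Product: 21 {(2S,3S)-7-methoxy-2-[3-methoxy-4-(triisopropylsilyloxy)phenyl]-5-[(1S,3aS,4S,6aS)-4-[3-methoxy-4-(triisopropylsilyloxy)phenyl]tetrahydro-1H,3H-furo[3,4-c]furan-1-yl]-2,3-dihydro-1-benzofuran-3-yl}methanol, via bis-hemiketal 20 (not isolated)
Conditions: Et3SiH (8 equiv), BF3·OEt2 (4 equiv), CH2Cl2, −78 °C; Et3N then aq NaHCO3 at −78 °C
Reagents that add atoms: none
Why: Double intramolecular reductive etherification (hemiketalisation, then ionic hydrogenation of the two 2-aryl oxocarbenium ions); Et3SiH attacks each cation from the convex face of the cis-fused bicycle, trans to the neighbouring ring-fusion substituent, so H-1 and H-4 end cis to H-6a and H-3a and both aryl groups endo (1S,4S), the kinetic arrangement, which is preserved by the cold basic quench.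

Step 13
Reactants: 21 the bis(triisopropylsilyl) ether of step 12
Product: 22 4-[(1S,3aS,4S,6aS)-4-[(2S,3S)-2-(4-hydroxy-3-methoxyphenyl)-3-(hydroxymethyl)-7-methoxy-2,3-dihydro-1-benzofuran-5-yl]tetrahydro-1H,3H-furo[3,4-c]furan-1-yl]-2-methoxyphenol (CNP0303197.1)
Conditions: Bu4NF (2.5 equiv), AcOH (2.5 equiv), THF, 0 °C to rt
Reagents that add atoms: none
Why: Fluoride-mediated desilylation buffered with acetic acid frees both phenols without strong acid or base, so the acid-labile p-hydroxybenzylic ethers (endo,endo-furofuran and cis-dihydrobenzofuran) do not epimerise.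

**Compound list**
1 | vanillin | COc1cc(C=O)ccc1O | starting material
2 | 3-methoxy-4-(triisopropylsilyloxy)benzaldehyde | COc1cc(C=O)ccc1O[Si](C(C)C)(C(C)C)C(C)C | intermediate
3 | [3-methoxy-4-(triisopropylsilyloxy)phenyl]methanol | COc1cc(CO)ccc1O[Si](C(C)C)(C(C)C)C(C)C | intermediate
4 | 4-bromo-2-methoxyphenol | COc1cc(Br)ccc1O | starting material
5 | 4-bromo-2-iodo-6-methoxyphenol | COc1cc(Br)cc(I)c1O | intermediate
6 | 5-bromo-1-iodo-3-methoxy-2-{[3-methoxy-4-(triisopropylsilyloxy)benzyl]oxy}benzene | COc1cc(Br)cc(I)c1OCc1ccc(O[Si](C(C)C)(C(C)C)C(C)C)c(OC)c1 | intermediate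
7 | ethyl diazoacetate | CCOC(=O)C=[N+]=[N-] | starting material
8 | ethyl 2-(5-bromo-3-methoxy-2-{[3-methoxy-4-(triisopropylsilyloxy)benzyl]oxy}phenyl)-2-diazoacetate | CCOC(=O)C(=[N+]=[N-])c1cc(Br)cc(OC)c1OCc1ccc(O[Si](C(C)C)(C(C)C)C(C)C)c(OC)c1 | intermediate
9 | ethyl (2S,3R)-5-bromo-7-methoxy-2-[3-methoxy-4-(triisopropylsilyloxy)phenyl]-2,3-dihydro-1-benzofuran-3-carboxylate (cis) | Brc1cc(OC)c2c(c1)[C@@H](C(=O)OCC)[C@@H](c1ccc(O[Si](C(C)C)(C(C)C)C(C)C)c(OC)c1)O2 | intermediate
10 | {(2S,3S)-5-bromo-7-methoxy-2-[3-methoxy-4-(triisopropylsilyloxy)phenyl]-2,3-dihydro-1-benzofuran-3-yl}methanol | Brc1cc(OC)c2c(c1)[C@@H](CO)[C@@H](c1ccc(O[Si](C(C)C)(C(C)C)C(C)C)c(OC)c1)O2 | intermediate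
11 | (4-bromo-2-methoxyphenoxy)triisopropylsilane | COc1cc(Br)ccc1O[Si](C(C)C)(C(C)C)C(C)C | intermediate
12 | tetraethyl ethane-1,1,2,2-tetracarboxylate | CCOC(=O)C(C(=O)OCC)C(C(=O)OCC)C(=O)OCC | starting material
13 | 2,3-bis(hydroxymethyl)butane-1,4-diol | OCC(CO)C(CO)CO | intermediate
14 | (3S,4R)-3,4-bis(hydroxymethyl)oxolan-2-one (cis mono-lactone diol) | O=C1OC[C@@H](CO)[C@H]1CO | intermediate
15 | (3aS,6aS)-tetrahydrofuro[3,4-c]furan-1,4-dione | O=C1OC[C@@H]2[C@H]1COC2=O | intermediate
16 | lithium {(2S,3S)-5-lithio-7-methoxy-2-[3-methoxy-4-(triisopropylsilyloxy)phenyl]-2,3-dihydro-1-benzofuran-3-yl}methanolate | [Li]c1cc(OC)c2c(c1)[C@@H](CO[Li])[C@@H](c1ccc(O[Si](C(C)C)(C(C)C)C(C)C)c(OC)c1)O2 | intermediate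
17 | lithium hemiketalate of the mono-adduct of 16 to 15 (one lactone retained; hemiketal carbon undefined) | O=C1OC[C@@H]2[C@H]1COC2(O[Li])c1cc(OC)c3c(c1)[C@@H](CO[Li])[C@@H](c1ccc(O[Si](C(C)C)(C(C)C)C(C)C)c(OC)c1)O3 | intermediate
18 | [3-methoxy-4-(triisopropylsilyloxy)phenyl]lithium | [Li]c1ccc(O[Si](C(C)C)(C(C)C)C(C)C)c(OC)c1 | intermediate
19 | (2S,3S)-1-[(2S,3S)-3-(hydroxymethyl)-7-methoxy-2-[3-methoxy-4-(triisopropylsilyloxy)phenyl]-2,3-dihydro-1-benzofuran-5-yl]-2,3-bis(hydroxymethyl)-4-[3-methoxy-4-(triisopropylsilyloxy)phenyl]butane-1,4-dione | O=C(c1ccc(O[Si](C(C)C)(C(C)C)C(C)C)c(OC)c1)[C@H](CO)[C@@H](CO)C(=O)c1cc(OC)c2c(c1)[C@@H](CO)[C@@H](c1ccc(O[Si](C(C)C)(C(C)C)C(C)C)c(OC)c1)O2 | intermediate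
20 | cyclic bis-hemiketal of 19 (1,4-diaryl-1,4-dihydroxytetrahydrofuro[3,4-c]furan; hemiketal carbons undefined) | OC1(c2ccc(O[Si](C(C)C)(C(C)C)C(C)C)c(OC)c2)OC[C@@H]2[C@H]1COC2(O)c1cc(OC)c2c(c1)[C@@H](CO)[C@@H](c1ccc(O[Si](C(C)C)(C(C)C)C(C)C)c(OC)c1)O2 | intermediate
21 | {(2S,3S)-7-methoxy-2-[3-methoxy-4-(triisopropylsilyloxy)phenyl]-5-[(1S,3aS,4S,6aS)-4-[3-methoxy-4-(triisopropylsilyloxy)phenyl]tetrahydro-1H,3H-furo[3,4-c]furan-1-yl]-2,3-dihydro-1-benzofuran-3-yl}methanol | COc1cc([C@H]2OC[C@@H]3[C@H]2CO[C@@H]3c2cc(OC)c3c(c2)[C@@H](CO)[C@@H](c2ccc(O[Si](C(C)C)(C(C)C)C(C)C)c(OC)c2)O3)ccc1O[Si](C(C)C)(C(C)C)C(C)C | intermediate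
22 | 4-[(1S,3aS,4S,6aS)-4-[(2S,3S)-2-(4-hydroxy-3-methoxyphenyl)-3-(hydroxymethyl)-7-methoxy-2,3-dihydro-1-benzofuran-5-yl]tetrahydro-1H,3H-furo[3,4-c]furan-1-yl]-2-methoxyphenol | COc1cc([C@H]2OC[C@@H]3[C@H]2CO[C@@H]3c2cc(OC)c3c(c2)[C@@H](CO)[C@@H](c2ccc(O)c(OC)c2)O3)ccc1O | target

**Step count and risks**
Total steps: 13. Longest linear sequence: 9 (steps 1, 2, 4, 5, 6, 7, 11, 12, 13, from vanillin).

Steps most likely to fail:

Step 10 (new desymmetrising double oxidative lactonisation). Enantiotopos selectivity on a small, strongly chelating tetraol is untested, and the meso 2,8-dione or trans mono-lactones may dominate. The fallback sets out from 13 and comes back at 15, using established reaction types only. Lipase-catalysed desymmetrising acetylation of the two prochiral 1,3-diol units (Amano lipase PS, vinyl acetate, THF, 30 °C) gives (2R,3R)-2,3-bis(acetoxymethyl)butane-1,4-diol F1. Oxidation of its two free primary alcohols (TEMPO, NaOCl, NaClO2, MeCN/phosphate buffer) gives (2S,3S)-2,3-bis(acetoxymethyl)butanedioic acid F2. Warming F2 in 2 M aqueous HCl removes the acetates and both γ-hydroxy acids lactonise to 15.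

Step 11 (one-pot unsymmetrical double arylation). Mono-addition may not be clean, or the second lactone of 17 may be too sluggish at −78 °C, and warming risks collapse of the hemiketalate and over-addition. The fallback sets out from 15, 11 and 10 and comes back at 21, masking the first carbonyl before the second aryl group is brought in. Aryllithium 18 (1.0 equiv, from 11) is added to excess 15 and quenched to give (3S,4S)-3-(hydroxymethyl)-4-[3-methoxy-4-(triisopropylsilyloxy)benzoyl]oxolan-2-one F3. Treatment with MeOH, HC(OMe)3 and PPTS converts it into the purifiable cyclic methyl ketal (3aS,6aS)-4-methoxy-4-[3-methoxy-4-(triisopropylsilyloxy)phenyl]tetrahydro-1H,3H-furo[3,4-c]furan-1-one F4. Aryllithium 16 (from 10) can then add only to the single remaining lactone, giving the ketal hydroxy ketone [(3S,4S)-4-(hydroxymethyl)-5-methoxy-5-[3-methoxy-4-(triisopropylsilyloxy)phenyl]oxolan-3-yl][(2S,3S)-3-(hydroxymethyl)-7-methoxy-2-[3-methoxy-4-(triisopropylsilyloxy)phenyl]-2,3-dihydro-1-benzofuran-5-yl]methanone F5. F5 is reduced under the step 12 conditions, which convert methyl ketal and hemiketal alike, to give 21.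

Step 12 (double ionic reduction). The open-chain diketone 19 has two epimerisable α-centres, and the electron-rich benzylic ethers of the product can re-ionise (epimerisation to exo-aryl, or over-reduction) if BF3 contact is not kept cold and short. The fallback sets out from 15, 10 and 11 and comes back at 21, ring by ring, so that each benzylic centre is set and checked separately and no open 1,4-diketone is present. Aryllithium 16 (limiting) is added to excess 15 and quenched to give (3S,4S)-4-{(2S,3S)-3-(hydroxymethyl)-7-methoxy-2-[3-methoxy-4-(triisopropylsilyloxy)phenyl]-2,3-dihydro-1-benzofuran-5-carbonyl}-3-(hydroxymethyl)oxolan-2-one F6. A single Et3SiH/BF3·OEt2 reduction at −78 °C (the classical furofuranone mode) gives the endo-aryl lactone (3aS,4S,6aS)-4-{(2S,3S)-3-(hydroxymethyl)-7-methoxy-2-[3-methoxy-4-(triisopropylsilyloxy)phenyl]-2,3-dihydro-1-benzofuran-5-yl}tetrahydro-1H,3H-furo[3,4-c]furan-1-one F7, which is purified and its configuration confirmed by NOE. Addition of 18 to F7 gives the hydroxy ketone [(3S,4S,5S)-5-{(2S,3S)-3-(hydroxymethyl)-7-methoxy-2-[3-methoxy-4-(triisopropylsilyloxy)phenyl]-2,3-dihydro-1-benzofuran-5-yl}-4-(hydroxymethyl)oxolan-3-yl][3-methoxy-4-(triisopropylsilyloxy)phenyl]methanone F8, and a second single reduction gives 21.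

Further compounds
F1 | step 10 | (2R,3R)-2,3-bis(acetoxymethyl)butane-1,4-diol | OC[C@H](COC(C)=O)[C@@H](COC(C)=O)CO
F2 | step 10 | (2S,3S)-2,3-bis(acetoxymethyl)butanedioic acid | OC(=O)[C@H](COC(C)=O)[C@@H](COC(C)=O)C(=O)O
F3 | step 11 | (3S,4S)-3-(hydroxymethyl)-4-[3-methoxy-4-(triisopropylsilyloxy)benzoyl]oxolan-2-one | O=C1OC[C@@H](C(=O)c2ccc(O[Si](C(C)C)(C(C)C)C(C)C)c(OC)c2)[C@H]1CO
F4 | step 11 | (3aS,6aS)-4-methoxy-4-[3-methoxy-4-(triisopropylsilyloxy)phenyl]tetrahydro-1H,3H-furo[3,4-c]furan-1-one | COC1(c2ccc(O[Si](C(C)C)(C(C)C)C(C)C)c(OC)c2)OC[C@@H]2[C@H]1COC2=O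
F5 | step 11 | [(3S,4S)-4-(hydroxymethyl)-5-methoxy-5-[3-methoxy-4-(triisopropylsilyloxy)phenyl]oxolan-3-yl][(2S,3S)-3-(hydroxymethyl)-7-methoxy-2-[3-methoxy-4-(triisopropylsilyloxy)phenyl]-2,3-dihydro-1-benzofuran-5-yl]methanone | COC1(c2ccc(O[Si](C(C)C)(C(C)C)C(C)C)c(OC)c2)OC[C@@H](C(=O)c2cc(OC)c3c(c2)[C@@H](CO)[C@@H](c2ccc(O[Si](C(C)C)(C(C)C)C(C)C)c(OC)c2)O3)[C@H]1CO
F6 | step 12 | (3S,4S)-4-{(2S,3S)-3-(hydroxymethyl)-7-methoxy-2-[3-methoxy-4-(triisopropylsilyloxy)phenyl]-2,3-dihydro-1-benzofuran-5-carbonyl}-3-(hydroxymethyl)oxolan-2-one | O=C1OC[C@@H](C(=O)c2cc(OC)c3c(c2)[C@@H](CO)[C@@H](c2ccc(O[Si](C(C)C)(C(C)C)C(C)C)c(OC)c2)O3)[C@H]1CO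
F7 | step 12 | (3aS,4S,6aS)-4-{(2S,3S)-3-(hydroxymethyl)-7-methoxy-2-[3-methoxy-4-(triisopropylsilyloxy)phenyl]-2,3-dihydro-1-benzofuran-5-yl}tetrahydro-1H,3H-furo[3,4-c]furan-1-one | O=C1OC[C@@H]2[C@H]1CO[C@@H]2c1cc(OC)c2c(c1)[C@@H](CO)[C@@H](c1ccc(O[Si](C(C)C)(C(C)C)C(C)C)c(OC)c1)O2
F8 | step 12 | [(3S,4S,5S)-5-{(2S,3S)-3-(hydroxymethyl)-7-methoxy-2-[3-methoxy-4-(triisopropylsilyloxy)phenyl]-2,3-dihydro-1-benzofuran-5-yl}-4-(hydroxymethyl)oxolan-3-yl][3-methoxy-4-(triisopropylsilyloxy)phenyl]methanone | O=C(c1ccc(O[Si](C(C)C)(C(C)C)C(C)C)c(OC)c1)[C@@H]1CO[C@H](c2cc(OC)c3c(c2)[C@@H](CO)[C@@H](c2ccc(O[Si](C(C)C)(C(C)C)C(C)C)c(OC)c2)O3)[C@@H]1CO
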